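**Strategy.** The ten-membered ring and the α-methylene lactone are traced back to one four-membered ring. C5 (ring alkene) and C11 (lactone α-carbon) both sit on the C6–C7 bond, so C4=C5 and C11=C13 can be stored as a single cyclobutene bond C5=C11 beside a C4 isopropenyl group. In one operation ruthenium opens that cyclobutene, leaves the C11=C13 acrylate and closes C4=C5 (Z) of the carbocycle. The precursor is a methyl trans-3-silyloxy-4-alkylcyclobut-1-ene-1-carboxylate whose side chain carries the C8 angelate, a C10 ketone, the C1 and C3 silyl ethers and the isopropenyl terminus. It is assembled by a boron aldol (C8–C9) from a resolved cyclobutene aldehyde and a methyl ketone.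

Key step: step 19

Remark (labels): germacranolide numbering is used: C1–C10 ring carbons, O6 and O8 on C6 and C8, C7–C11(=C13)–C12 the acrylate/lactone unit, C14 the methylene on C10, C15 the methyl on C4.
Remark (precursor design): the skeleton of the cyclobutene precursor is kept. O8 carries its final angelate before the key step so that only O6 can lactonise later. All three ethers are triethylsilyl (least bulk beside the two reacting alkenes, one deprotection at the end). Metathesis is begun under ethylene so that either regiochemistry of ring opening leads on.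
Remark (handling, assumption): a 3-oxygenated cyclobutene can open thermally (conrotatory, donor outward), so 11–17, 27 and 30 are assumed to need handling at or below about 35 °C, and the ring is opened before anything is heated.
Remark (assumption): the sense of the lipase and Sharpless resolutions is taken from the usual empirical models and, like that of the Ipc-controlled aldol, would be confirmed on the first batch.

Step 1
Reactants: 1 1,1,3,3-tetramethoxypropane
Product: 3 sodium (E)-3-oxoprop-1-en-1-olate, via malonaldehyde 2 (not isolated)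
Conditions: 1 M aq. HCl (cat.), 50 °C; then NaOH (1.0 equiv), 0 °C; freeze-dry
Reagents that add atoms: water, O; sodium hydroxide, [Na+].[OH-]
Why: Acid-catalysed acetal hydrolysis frees malonaldehyde, whose acidic enol is deprotonated to the extended (E)-enolate, the geometry that later fixes O6 and C8 trans.

Step 2
Reactants: 3 sodium (E)-3-oxoprop-1-en-1-olate
Product: 4 (E)-3-(triethylsilyloxy)prop-2-enal
Conditions: Et3SiCl, THF, 0 → 23 °C
Reagents that add atoms: chlorotriethylsilane, CC[Si](Cl)(CC)CC
Why: O-Silylation of the vinylogous carboxylate by the hard silyl chloride should give the vinylogous silyl formate with the E geometry retained.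

Step 3
Reactants: 4 (E)-3-(triethylsilyloxy)prop-2-enal
Product: 6 (E)-1,3-bis(triethylsilyloxy)prop-1-ene, via allylic alcohol 5 (not isolated)
Conditions: iBu2AlH, CH2Cl2, −78 °C; aq. potassium sodium tartrate; then Et3SiCl, imidazole, CH2Cl2, 0 °C
Reagents that add atoms: chlorotriethylsilane, CC[Si](Cl)(CC)CC
Why: 1,2-Hydride reduction of the enal and base-mediated silylation give an electron-rich E enol ether, a silyl ether being used at O8 because an ester there could ionise to a silyloxyallyl cation.

Step 4
Reactants: 6 (E)-1,3-bis(triethylsilyloxy)prop-1-ene; 7 trichloroacetyl chloride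
Product: 9 racemic (3R*,4R*)-2,2-dichloro-3-(triethylsilyloxy)-4-[(triethylsilyloxy)methyl]cyclobutan-1-one, via dichloroketene 8 (not isolated)
Conditions: Zn–Cu couple, Et2O/DME, 20 °C, slow addition of 7
Reagents that add atoms: none
Why: Ketene–alkene [2+2] cycloaddition in which the ketene carbonyl carbon (future C11) bonds to the nucleophilic C7 and the CCl2 carbon (C5) to the oxygen-bearing C6, the suprafacial addition to the E enol ether placing O6 and C8 trans.

Step 5
Reactants: 9 racemic dichlorocyclobutanone
Product: 10 racemic (2R*,3S*)-3-(triethylsilyloxy)-2-[(triethylsilyloxy)methyl]cyclobutan-1-one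
Conditions: Zn, AcOH, TMEDA, EtOH, 0 → 23 °C
Reagents that add atoms: none
Why: Reductive dechlorination by zinc through protonated zinc enolates, the buffered medium sparing the silyl ethers and leaving C6 and C7 untouched.

Step 6
Reactants: 10 racemic cyclobutanone
Product: 11 racemic (3S*,4R*)-3-(triethylsilyloxy)-4-[(triethylsilyloxy)methyl]cyclobut-1-en-1-yl trifluoromethanesulfonate
Conditions: KN(SiMe3)2, N-(5-chloropyridin-2-yl)bis(trifluoromethanesulfonimide), THF, −78 °C
Reagents that add atoms: N-(5-chloropyridin-2-yl)bis(trifluoromethanesulfonimide), FC(F)(F)S(=O)(=O)N(c1ccc(Cl)cn1)S(=O)(=O)C(F)(F)F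
Why: Kinetic deprotonation by the bulky amide at the unsubstituted C5 methylene and O-sulfonylation give the enol triflate, the low temperature preventing β-elimination of the C6 silyloxy group.

Step 7
Reactants: 11 racemic enol triflate
Product: 13 racemic methyl (3S*,4R*)-3-hydroxy-4-(hydroxymethyl)cyclobut-1-ene-1-carboxylate, via bis-silyl ester 12 (not isolated)
Conditions: Pd(OAc)2, dppf, CO (1 atm), MeOH, Et3N, DMF, 23 °C; then PPTS, MeOH, 0 → 23 °C
Reagents that add atoms: carbon monoxide, [C-]#[O+]; methanol, CO
Why: Palladium-catalysed methoxycarbonylation of the enol triflate puts the C12 ester on C11, and acid-catalysed methanolysis then frees both hydroxyls so that the secondary one can be resolved.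

Step 8
Reactants: 13 racemic diol ester
Product: 14 methyl (3S,4R)-4-(acetoxymethyl)-3-hydroxycyclobut-1-ene-1-carboxylate
Conditions: Amano lipase PS (Burkholderia cepacia), vinyl acetate, MTBE, 25 °C, run beyond half conversion of the secondary hydroxyl
Reagents that add atoms: vinyl acetate, CC(=O)OC=C
Why: Lipase-catalysed irreversible acyl transfer (kinetic resolution) in which the primary hydroxyl is acetylated in both enantiomers but the secondary one only in the (3R,4S) enantiomer, as the empirical size rule for lipases predicts (large substituted C4 against small vinylic C2), so the slow (3S,4R) monoacetate remains.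

Step 9
Reactants: 14 (3S,4R)-monoacetate
Product: 15 methyl (3S,4R)-4-(acetoxymethyl)-3-(triethylsilyloxy)cyclobut-1-ene-1-carboxylate
Conditions: Et3SiCl, imidazole, CH2Cl2, 0 °C
Reagents that add atoms: chlorotriethylsilane, CC[Si](Cl)(CC)CC
Why: Standard silylation of the resolved secondary allylic alcohol with the group that is removed together with the other two at the end.

Step 10
Reactants: 15 silyl ether acetate
Product: 16 methyl (3S,4R)-4-(hydroxymethyl)-3-(triethylsilyloxy)cyclobut-1-ene-1-carboxylate
Conditions: immobilised Candida antarctica lipase B, pH 7 phosphate buffer/MTBE, 25 °C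
Reagents that add atoms: none
Why: Enzymatic hydrolysis of the primary acetate at neutral pH leaves the conjugated methyl ester and the silyl ether intact, whereas alkoxide bases could add to C5 of the strained enoate.

Step 11
Reactants: 16 primary alcohol
Product: 17 methyl (3S,4S)-4-formyl-3-(triethylsilyloxy)cyclobut-1-ene-1-carboxylate
Conditions: Dess–Martin periodinane, NaHCO3, CH2Cl2, 0 °C; used at once
Reagents that add atoms: none
Why: Dess–Martin oxidation under buffered conditions gives the α-branched aldehyde without epimerising C7, β-elimination of O6 being impossible because it would create a cyclobutadiene.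

Step 12
Reactants: 18 3,3-dimethoxybutan-2-one; 19 methacrolein
Product: 21 racemic 5-hydroxy-2,2-dimethoxy-6-methylhept-6-en-3-one, via lithium enolate 20 (not isolated)
Conditions: LiN(iPr)2, THF, −78 °C; then 19, −78 °C; aq. NH4Cl
Reagents that add atoms: none
Why: Aldol addition of the kinetic lithium enolate (the ketone can enolise only at its methyl group) to the aldehyde carbonyl of the enal gives the β-hydroxy ketone carrying C9, C10, C1–C4 and C15.

Step 13
Reactants: 21 racemic aldol
Product: 22 (5S)-5-hydroxy-2,2-dimethoxy-6-methylhept-6-en-3-one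
Conditions: Ti(OiPr)4 (0.2 equiv), D-(−)-diisopropyl tartrate (0.3 equiv), tBuOOH (0.6 equiv), 4 Å molecular sieves, CH2Cl2, −20 °C
Reagents that add atoms: none
Why: Sharpless kinetic resolution of the secondary allylic alcohol, in which the D-tartrate catalyst epoxidises the (5R) enantiomer much faster, so the (5S) alcohol (C3 of the target) should be recovered enantiopure once conversion passes about 55%.

Step 14
Reactants: 22 (5S)-aldol
Product: 23 (3S,5S)-2,2-dimethoxy-6-methylhept-6-ene-3,5-diol
Conditions: Me4NBH(OAc)3, MeCN/AcOH (1:1), −30 °C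
Reagents that add atoms: none
Why: Evans–Saksena reduction in which the C3 hydroxyl binds the borohydride and delivers hydride intramolecularly through a chair transition state, giving the 1,3-anti diol and setting C1 as S.

Step 15
Reactants: 23 anti-diol ketal
Product: 24 (3S,5S)-3,5-dihydroxy-6-methylhept-6-en-2-one
Conditions: 0.5 M aq. HCl (cat.), THF, 0 → 23 °C
Reagents that add atoms: water, O
Why: Acid-catalysed ketal hydrolysis unmasks the C10 methyl ketone at the diol stage, before acid-labile silyl ethers are introduced.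

Step 16
Reactants: 24 dihydroxy ketone
Product: 25 (3S,5S)-6-methyl-3,5-bis(triethylsilyloxy)hept-6-en-2-one
Conditions: Et3SiCl, imidazole, DMAP (cat.), DMF, 0 → 23 °C
Reagents that add atoms: chlorotriethylsilane, CC[Si](Cl)(CC)CC
Why: Double silylation of the two secondary hydroxyls gives the methyl ketone fragment with O1 and O3 protected.

Step 17
Reactants: 25 methyl ketone; 17 cyclobutene aldehyde
Product: 27 methyl (3S,4R)-4-[(1R,4S,6S)-1-hydroxy-7-methyl-3-oxo-4,6-bis(triethylsilyloxy)oct-7-en-1-yl]-3-(triethylsilyloxy)cyclobut-1-ene-1-carboxylate, via boron enolate 26 (not isolated)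
Conditions: Ipc2BCl (enantiomer as required for the 8R alcohol), Et3N, Et2O, 0 °C; then 17, −78 → −20 °C; then MeOH, pH 7 buffer, H2O2, 0 °C
Reagents that add atoms: none
Why: Boron aldol of the methyl-side enolate in which the isopinocampheyl ligands of the chosen reagent enantiomer should direct attack to the re face of the aldehyde, which is also the Felkin–Anh face if the vinylic ring carbon C11 acts as the large group, so that C8 is set R while C1, C3, C6 and C7 are untouched under these non-basic conditions.

Step 18
Reactants: 27 aldol adduct; 28 angelic acid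
Product: 30 methyl (3S,4R)-4-[(1R,4S,6S)-7-methyl-1-{[(2Z)-2-methylbut-2-enoyl]oxy}-3-oxo-4,6-bis(triethylsilyloxy)oct-7-en-1-yl]-3-(triethylsilyloxy)cyclobut-1-ene-1-carboxylate, via mixed anhydride 29 (not isolated)
Conditions: 28, 2,4,6-trichlorobenzoyl chloride, Et3N, toluene, 23 °C; then 27, toluene, 23 → 35 °C (no DMAP)
Reagents that add atoms: none
Why: Acyl transfer from the preformed mixed anhydride (Yamaguchi-type, attack at the less hindered angeloyl carbonyl) esterifies O8 without a nucleophilic catalyst or strong heating, which should keep the Z alkene, avoid β-elimination towards the C10 ketone and spare the cyclobutene.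

Step 19
Reactants: 30 cyclobutene precursor
Product: 32 methyl 2-[(1R,2S,3Z,5S,7S,10R)-4-methyl-10-{[(2Z)-2-methylbut-2-enoyl]oxy}-8-oxo-2,5,7-tris(triethylsilyloxy)cyclodec-3-en-1-yl]prop-2-enoate, via triene 31 (not isolated)
Conditions: second-generation Hoveyda–Grubbs catalyst RuCl2(H2IMes)(=CH-C6H4-2-OiPr) (10 mol%), ethylene (1 atm), CH2Cl2 (5 mM), 23 °C; then argon sparge, dilution with toluene to 0.5 mM, more catalyst (10 mol%), 1,4-benzoquinone, 80 °C
Reagents that add atoms: ethylene, C=C
Why: Proposed new method: a ruthenium methylidene adds across the strained C5=C11 bond and cycloreverts; whichever way round it adds, turnover with ethylene gives the same triene 31 (C5 vinyl group, C11=C13 acrylate methylene), and once ethylene is swept out the C5 alkylidene undergoes ring-closing metathesis with the C4 isopropenyl alkene, the closest known chemistry being ring-opening cross-metathesis and ring-rearrangement metathesis of cyclobutenes (including cyclobutene-1-carboxylates with second-generation ruthenium carbenes), not yet extended to a ten-membered ring with a trisubstituted alkene. The ten-membered carbocycle is closed by macrocyclic diene ring-closing metathesis (C4=C5 formed, ethylene lost), and the release of cyclobutene strain in the first stage makes ring opening irreversible. No stereocentre is formed; C1, C3, C6, C7 and C8 are carried through unchanged. The step needs ring-size control, cyclisation instead of oligomerisation, and Z geometry: the C10 ketone removes the only alkene that could close a six-membered ring, the acrylate and angelate alkenes are too electron-poor and hindered to compete, sub-millimolar dilution disfavours cross-metathesis, and a trisubstituted alkene in a ten-membered ring should strongly prefer the cis-ring (4Z) isomer. Opening the ring at ambient temperature before heating also removes the risk of thermal conrotatory opening of the 3-silyloxycyclobutene.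

Step 20
Reactants: 32 macrocyclic ketone
Product: 33 methyl 2-[(1R,2S,3Z,5S,7S,10R)-4-methyl-8-methylidene-10-{[(2Z)-2-methylbut-2-enoyl]oxy}-2,5,7-tris(triethylsilyloxy)cyclodec-3-en-1-yl]prop-2-enoate
Conditions: Zn, CH2Br2, TiCl4, THF (reagent aged at 5 °C); then 32, CH2Cl2, 0 → 23 °C
Reagents that add atoms: dibromomethane, BrCBr
Why: Lombardo methylenation, whose non-basic zinc–titanium methylene reagent converts the C10 ketone into the C10=C14 methylene without touching the ester carbonyls, epimerising C1 or eliminating the β-angelate.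

Step 21
Reactants: 33 tris-silyl ether
Product: 35 CNP0175889.6, via triol ester 34 (not isolated)
Conditions: HF·pyridine, pyridine, THF, 0 → 23 °C; then PPTS (cat.), CH2Cl2, 23 °C
Reagents that add atoms: none
Why: Fluoride-mediated desilylation frees three hydroxyls and O6 then attacks the acrylate carbonyl C12 (5-exo-trig acyl substitution, loss of methanol) to close the cis-fused α-methylene-γ-lactone, the mildly acidic medium suppressing angelate migration and O8 being blocked.

**Compound list**

1 | 1,1,3,3-tetramethoxypropane | COC(OC)CC(OC)OC | starting material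
2 | malonaldehyde (enol form, (E)-3-hydroxyprop-2-enal) | O=C/C=C/O | intermediate
3 | sodium (E)-3-oxoprop-1-en-1-olate | [Na+].[O-]/C=C/C=O | intermediate
4 | (E)-3-(triethylsilyloxy)prop-2-enal | CC[Si](CC)(CC)O/C=C/C=O | intermediate
5 | (E)-3-(triethylsilyloxy)prop-2-en-1-ol | CC[Si](CC)(CC)O/C=C/CO | intermediate
6 | (E)-1,3-bis(triethylsilyloxy)prop-1-ene | CC[Si](CC)(CC)O/C=C/CO[Si](CC)(CC)CC | intermediate
7 | trichloroacetyl chloride | ClC(=O)C(Cl)(Cl)Cl | starting material
8 | dichloroketene | ClC(Cl)=C=O | intermediate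
9 | racemic (3R*,4R*)-2,2-dichloro-3-(triethylsilyloxy)-4-[(triethylsilyloxy)methyl]cyclobutan-1-one (trans; enantiomer of the target series drawn) | O=C1C(Cl)(Cl)[C@H](O[Si](CC)(CC)CC)[C@H]1CO[Si](CC)(CC)CC | intermediate
10 | racemic (2R*,3S*)-3-(triethylsilyloxy)-2-[(triethylsilyloxy)methyl]cyclobutan-1-one (trans; one enantiomer drawn) | O=C1C[C@H](O[Si](CC)(CC)CC)[C@H]1CO[Si](CC)(CC)CC | intermediate
11 | racemic (3S*,4R*)-3-(triethylsilyloxy)-4-[(triethylsilyloxy)methyl]cyclobut-1-en-1-yl trifluoromethanesulfonate (one enantiomer drawn) | FC(F)(F)S(=O)(=O)OC1=C[C@H](O[Si](CC)(CC)CC)[C@H]1CO[Si](CC)(CC)CC | intermediate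
12 | racemic methyl (3S*,4R*)-3-(triethylsilyloxy)-4-[(triethylsilyloxy)methyl]cyclobut-1-ene-1-carboxylate (one enantiomer drawn) | COC(=O)C1=C[C@H](O[Si](CC)(CC)CC)[C@H]1CO[Si](CC)(CC)CC | intermediate
13 | racemic methyl (3S*,4R*)-3-hydroxy-4-(hydroxymethyl)cyclobut-1-ene-1-carboxylate (one enantiomer drawn) | COC(=O)C1=C[C@H](O)[C@H]1CO | intermediate
14 | methyl (3S,4R)-4-(acetoxymethyl)-3-hydroxycyclobut-1-ene-1-carboxylate | COC(=O)C1=C[C@H](O)[C@H]1COC(C)=O | intermediate
15 | methyl (3S,4R)-4-(acetoxymethyl)-3-(triethylsilyloxy)cyclobut-1-ene-1-carboxylate | COC(=O)C1=C[C@H](O[Si](CC)(CC)CC)[C@H]1COC(C)=O | intermediate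
16 | methyl (3S,4R)-4-(hydroxymethyl)-3-(triethylsilyloxy)cyclobut-1-ene-1-carboxylate | COC(=O)C1=C[C@H](O[Si](CC)(CC)CC)[C@H]1CO | intermediate
17 | methyl (3S,4S)-4-formyl-3-(triethylsilyloxy)cyclobut-1-ene-1-carboxylate | COC(=O)C1=C[C@H](O[Si](CC)(CC)CC)[C@H]1C=O | intermediate
18 | 3,3-dimethoxybutan-2-one | CC(=O)C(C)(OC)OC | starting material
19 | methacrolein | CC(=C)C=O | starting material
20 | lithium 3,3-dimethoxybut-1-en-2-olate | [Li+].[O-]C(=C)C(C)(OC)OC | intermediate
21 | racemic 5-hydroxy-2,2-dimethoxy-6-methylhept-6-en-3-one | CC(=C)C(O)CC(=O)C(C)(OC)OC | intermediate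
22 | (5S)-5-hydroxy-2,2-dimethoxy-6-methylhept-6-en-3-one | CC(=C)[C@@H](O)CC(=O)C(C)(OC)OC | intermediate
23 | (3S,5S)-2,2-dimethoxy-6-methylhept-6-ene-3,5-diol | CC(=C)[C@@H](O)C[C@H](O)C(C)(OC)OC | intermediate
24 | (3S,5S)-3,5-dihydroxy-6-methylhept-6-en-2-one | CC(=C)[C@@H](O)C[C@H](O)C(C)=O | intermediate
25 | (3S,5S)-6-methyl-3,5-bis(triethylsilyloxy)hept-6-en-2-one | CC(=C)[C@@H](O[Si](CC)(CC)CC)C[C@H](O[Si](CC)(CC)CC)C(C)=O | intermediate
26 | bis(isopinocampheyl)boron enolate of 25 (boron on the C10 oxygen, C9=C10 enol; the Ipc ligands, of one hand, are drawn without stereodescriptors) | C=C(OB(C1CC2CC(C1C)C2(C)C)C1CC2CC(C1C)C2(C)C)[C@@H](O[Si](CC)(CC)CC)C[C@H](O[Si](CC)(CC)CC)C(C)=C | intermediate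
27 | methyl (3S,4R)-4-[(1R,4S,6S)-1-hydroxy-7-methyl-3-oxo-4,6-bis(triethylsilyloxy)oct-7-en-1-yl]-3-(triethylsilyloxy)cyclobut-1-ene-1-carboxylate | COC(=O)C1=C[C@H](O[Si](CC)(CC)CC)[C@H]1[C@H](O)CC(=O)[C@@H](O[Si](CC)(CC)CC)C[C@H](O[Si](CC)(CC)CC)C(C)=C | intermediate
28 | angelic acid, (2Z)-2-methylbut-2-enoic acid | C/C=C(/C)C(=O)O | starting material
29 | (2Z)-2-methylbut-2-enoic 2,4,6-trichlorobenzoic anhydride | C/C=C(/C)C(=O)OC(=O)c1c(Cl)cc(Cl)cc1Cl | intermediate
30 | methyl (3S,4R)-4-[(1R,4S,6S)-7-methyl-1-{[(2Z)-2-methylbut-2-enoyl]oxy}-3-oxo-4,6-bis(triethylsilyloxy)oct-7-en-1-yl]-3-(triethylsilyloxy)cyclobut-1-ene-1-carboxylate | COC(=O)C1=C[C@H](O[Si](CC)(CC)CC)[C@H]1[C@H](OC(=O)/C(C)=C\C)CC(=O)[C@@H](O[Si](CC)(CC)CC)C[C@H](O[Si](CC)(CC)CC)C(C)=C | intermediate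
31 | methyl (3R,4S)-2-methylidene-3-[(1R,4S,6S)-7-methyl-1-{[(2Z)-2-methylbut-2-enoyl]oxy}-3-oxo-4,6-bis(triethylsilyloxy)oct-7-en-1-yl]-4-(triethylsilyloxy)hex-5-enoate | C=C(C(=O)OC)[C@@H]([C@@H](O[Si](CC)(CC)CC)C=C)[C@H](OC(=O)/C(C)=C\C)CC(=O)[C@@H](O[Si](CC)(CC)CC)C[C@H](O[Si](CC)(CC)CC)C(C)=C | intermediate
32 | methyl 2-[(1R,2S,3Z,5S,7S,10R)-4-methyl-10-{[(2Z)-2-methylbut-2-enoyl]oxy}-8-oxo-2,5,7-tris(triethylsilyloxy)cyclodec-3-en-1-yl]prop-2-enoate | C=C(C(=O)OC)[C@H]1[C@@H](O[Si](CC)(CC)CC)/C=C(/C)[C@@H](O[Si](CC)(CC)CC)C[C@H](O[Si](CC)(CC)CC)C(=O)C[C@H]1OC(=O)/C(C)=C\C | intermediate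
33 | methyl 2-[(1R,2S,3Z,5S,7S,10R)-4-methyl-8-methylidene-10-{[(2Z)-2-methylbut-2-enoyl]oxy}-2,5,7-tris(triethylsilyloxy)cyclodec-3-en-1-yl]prop-2-enoate | C=C(C(=O)OC)[C@H]1[C@@H](O[Si](CC)(CC)CC)/C=C(/C)[C@@H](O[Si](CC)(CC)CC)C[C@H](O[Si](CC)(CC)CC)C(=C)C[C@H]1OC(=O)/C(C)=C\C | intermediate
34 | methyl 2-[(1S,2S,3Z,5S,7S,10R)-2,5,7-trihydroxy-4-methyl-8-methylidene-10-{[(2Z)-2-methylbut-2-enoyl]oxy}cyclodec-3-en-1-yl]prop-2-enoate | C=C(C(=O)OC)[C@H]1[C@@H](O)/C=C(/C)[C@@H](O)C[C@H](O)C(=C)C[C@H]1OC(=O)/C(C)=C\C | intermediate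
35 | CNP0175889.6, (3aR,4R,7S,9S,10Z,11aS)-7,9-dihydroxy-10-methyl-3,6-dimethylidene-2-oxo-2,3,3a,4,5,6,7,8,9,11a-decahydrocyclodeca[b]furan-4-yl (2Z)-2-methylbut-2-enoate | C=C1C(=O)O[C@H]2/C=C(/C)[C@@H](O)C[C@H](O)C(=C)C[C@@H](OC(=O)/C(C)=C\C)[C@@H]12 | target

**Step count.** 21 steps in total. The longest linear sequence is 16 steps (steps 1–11, then 17–21, from 1,1,3,3-tetramethoxypropane); the ketone fragment takes 5 steps (12–16).

**Steps most likely to fail**

1. Step 19 (key step). After ring opening, closure of the C5 alkylidene onto the hindered 1,1-disubstituted C4 alkene may be outrun by intermolecular metathesis and catalyst decay, so that the material stalls at the open triene or oligomerises. The fallback uses known reactions only, sets out from 30 and rejoins the route at 35. 30 is treated with the same ruthenium catalyst under ethylene alone at 23 °C, a known ring-opening cross-metathesis of a cyclobutene, and triene 31 is isolated. HF·pyridine and then PPTS remove the three silyl groups and close the lactone, giving (1R,4S,6S)-1-[(2S,3R)-2-ethenyl-4-methylidene-5-oxooxolan-3-yl]-4,6-dihydroxy-7-methyl-3-oxooct-7-en-1-yl angelate F1. With the lactone and free allylic hydroxyls now organising the chain, a conventional diene ring-closing metathesis (second-generation Grubbs catalyst RuCl2(H2IMes)(PCy3)(=CHPh), toluene, high dilution, 80 °C) should give the macrocyclic ketolactone F2. Lombardo methylenation (Zn/CH2Br2/TiCl4 in excess, free hydroxyls tolerated) then converts F2 into 35.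

2. Step 17. Facial selectivity at the aldehyde may be poor if the α-stereocentre C7 opposes the boron reagent, and C7 may partly epimerise before addition. The fallback sets out from 25 and 17 and rejoins at 30. The aldol is run with the other enantiomer of Ipc2BCl (or the 8S epimer is separated) to give the C8-epimeric alcohol F3. F3 is esterified with 28 under Mitsunobu conditions (PPh3, DIAD, toluene, 0 °C); displacement by the angelate anion inverts C8 and, because the acid is never activated, cannot isomerise the Z alkene, so 30 is reached directly.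

3. Step 18. The activated angeloyl unit may isomerise from Z to E, or the acyloxy group may undergo β-elimination towards the C10 ketone, during a slow acylation at low temperature. The fallback sets out from 27 and 28 and rejoins at 30. 28 is brominated (Br2, CH2Cl2, anti addition) to the racemic (2R*,3R*)-2,3-dibromo-2-methylbutanoic acid F4, which (COCl)2 converts into the acid chloride F5. F5 has no alkene and no α-hydrogen and acylates 27 (pyridine, CH2Cl2, 0 °C) to give the dibromo ester F6. NaI in acetone at 23 °C then effects stereospecific anti-debromination and regenerates the Z alkene of 30.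

**Further compounds**

F1 | step 19 | (1R,4S,6S)-1-[(2S,3R)-2-ethenyl-4-methylidene-5-oxooxolan-3-yl]-4,6-dihydroxy-7-methyl-3-oxooct-7-en-1-yl (2Z)-2-methylbut-2-enoate | C=C1C(=O)O[C@@H](C=C)[C@H]1[C@H](OC(=O)/C(C)=C\C)CC(=O)[C@@H](O)C[C@H](O)C(C)=C
F2 | step 19 | (3aR,4R,7S,9S,10Z,11aS)-7,9-dihydroxy-10-methyl-3-methylidene-2,6-dioxo-2,3,3a,4,5,6,7,8,9,11a-decahydrocyclodeca[b]furan-4-yl (2Z)-2-methylbut-2-enoate | C=C1C(=O)O[C@H]2/C=C(/C)[C@@H](O)C[C@H](O)C(=O)C[C@@H](OC(=O)/C(C)=C\C)[C@@H]12
F3 | step 17 | methyl (3S,4R)-4-[(1S,4S,6S)-1-hydroxy-7-methyl-3-oxo-4,6-bis(triethylsilyloxy)oct-7-en-1-yl]-3-(triethylsilyloxy)cyclobut-1-ene-1-carboxylate | COC(=O)C1=C[C@H](O[Si](CC)(CC)CC)[C@H]1[C@@H](O)CC(=O)[C@@H](O[Si](CC)(CC)CC)C[C@H](O[Si](CC)(CC)CC)C(C)=C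
F4 | step 18 | racemic (2R*,3R*)-2,3-dibromo-2-methylbutanoic acid ((2S,3S) drawn) | C[C@H](Br)[C@@](C)(Br)C(=O)O
F5 | step 18 | racemic (2R*,3R*)-2,3-dibromo-2-methylbutanoyl chloride ((2S,3S) drawn) | C[C@H](Br)[C@@](C)(Br)C(Cl)=O
F6 | step 18 | methyl (3S,4R)-4-[(1R,4S,6S)-1-{[(2R*,3R*)-2,3-dibromo-2-methylbutanoyl]oxy}-7-methyl-3-oxo-4,6-bis(triethylsilyloxy)oct-7-en-1-yl]-3-(triethylsilyloxy)cyclobut-1-ene-1-carboxylate (one acyl diastereomer drawn) | COC(=O)C1=C[C@H](O[Si](CC)(CC)CC)[C@H]1[C@H](OC(=O)[C@](C)(Br)[C@H](C)Br)CC(=O)[C@@H](O[Si](CC)(CC)CC)C[C@H](O[Si](CC)(CC)CC)C(C)=C
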